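## Analysis of the target

Target 27 is a 3,3'-linked dimer of two 4-aryl-3,4-dihydrocoumarins. The unprimed lactone is fused to ring A, a phloroglucinol-type arene with oxygen at C5, C7 and C8a. The primed lactone is fused to ring B, a fully substituted arene with oxygen at C5', C6', C7', C8' and C8a'. Each C4 carries a 4-hydroxyphenyl group. The four stereocentres are contiguous (C4–C3–C3'–C4') with configuration (4R,3S,3'S,4'R); in each lactone the C3 substituent and the C4 aryl group are cis, and both halves have the same sense, so the skeleton is C2-symmetric apart from the oxygenation of the benzo rings. C3 and C3' are α to aryl ester carbonyls and epimerisable, and the cis arrangement is expected to be the less stable one, so both must be set under kinetic control and kept from base afterwards. The aryl lactones open with nucleophiles, the diarylmethine carbons C4 and C4' can ionise in strong acid, and the tetrahydroxy ring B is oxidised by air once the phenols are free. The hard points are the C3–C3' bond between two tertiary carbons, each next to a diarylmethine, and C4, which sits on an arene carbon (C4a) flanked by two oxygen-bearing carbons. The strategy rests on the pattern C8a(O)/C4a/C5(O)/C6(H)/C7(O)/C8(H) of ring A: it is what an ynol ether (C4a, C5) and a 3-alkoxycyclobutenone (C6, C7, C8, C8a) give when combined, so C4 can be set as a propargylic centre on a slim alkyne and ring A grown on it afterwards.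

## Retrosynthetic reasoning

27 to 26. The eight phenols are unmasked last, so the O–alkyl bonds are cut first. Octaether 26 has ethyl ethers on ring A, because building blocks 4 and 9 bring ethoxy groups, and methyl ethers elsewhere. All earlier steps then run on material that is neither acidic nor air-sensitive. The forward step has to cleave eight aryl alkyl ethers without touching the lactones or the α-centres.

26 to 19 and 24. The primed lactone is cut at C3'–C4' and O1'–C2'. This is a formal [4+2] union of ortho-quinone methide 25, released from sulfone 24, with the carbene-bound enolate of active ester 19. The C3–C3' bond is not cut because it is the most congested bond of 27; leaving it inside 19 means it was made earlier as a simple enolate alkylation. The forward step has to set C3' and C4' cis and in the right absolute sense next to the existing C3/C4 pair.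

19 to 18, 15 and 14. C3–H is traced to lactone enol 17, which arises by decarboxylation of diacid 16. The extra carboxyl keeps C3 quaternary and non-epimerisable while ring A is built, supplies the lactone carbonyl C2, and is removed under neutral conditions where the C4 aryl group decides the face of protonation. Cutting O1–C2 of lactone 15 leads to phenol 14. All three esters are benzyl so that one hydrogenolysis of 15 frees both acids of 16.

14 to 8 and 9. Ring A is taken apart at C8a–C4a, C5–C6 and C8–C8a, leaving ynol ether 8 and cyclobutenone 9. Cutting here instead of at C4–C4a avoids creating C4 on a carbon flanked by two ortho oxygens. Each oxygen of ring A is placed by the building blocks, and the free hydroxyl appears at C8a, where the lactone needs it. The forward reaction has to be regioselective and must not disturb the propargylic centre.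

8 to 6, 5, 3 and 4. The malonate of 8 comes from the Meldrum's acid ring of 6 by alkoxide opening. The C3–C3' bond of 6 comes from C-alkylation of the enolate of 5 with a haloacetic ester. The C4–alkyne bond of 5 comes from asymmetric conjugate addition of ethoxyacetylene 4 to arylidene acceptor 3, which is the condensation product of 1 and 2. This places the only catalyst-controlled stereocentre of the ring A half on an unhindered acceptor.

24 to 23 and 1; 23 to 20. The benzylic carbon of 24 is attached to the single free position of phenol 23 by condensation with aldehyde 1. Phenol 23 comes from commercial 20 by introducing one oxygen ortho to a methoxy group.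

## Alternatives that were turned down

Alternative 1: The unprimed lactone is cut at C3–C4 and O1–C2. In the forward sense a chiral triazolium-derived carbene turns active ester A2 (the ring B lactone acetic acid derivative) into an azolium enolate, which adds to the ortho-quinone methide released from ring A sulfone A3 and gives octamethyl ether A1.
- For it: it is the most convergent plan; the last C–C bond and two stereocentres come from one catalytic step, and cis selectivity is inherent to the annulation.
- Against it: the methide carbon of the ring A quinone methide is flanked by a methoxy group. Sulfone A3 must be made from a symmetric trioxygenated phenol with a competing position between the two methoxy groups. A2 still needs its own asymmetric construction of the ring B lactone, so the difficult fully substituted ring B chemistry is only moved earlier.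
- Comparison: on convergence and catalyst-controlled cis formation at C3/C4 it is at least as strong as the chosen route, which relies on substrate-controlled protonation in step 6. The chosen route offers a C4 centre set on a slim alkyne acceptor, a ring A whose substitution is unambiguous by construction, and one quinone methide annulation instead of two.

Alternative 2: Ring B is disconnected at C5'–C4a'. Heating the squarate-derived cyclobutenone A5 opens it to a dienylketene that closes to the hydroquinone A4.
- For it: it builds the hardest arene of the target with every oxygen placed by construction, under neutral thermal conditions, and with the C4' centre fixed before aromatisation.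
- Against it: A4 is an air-sensitive hydroquinone whose lactone carbon is still at the acetal level and whose C3' arm is a tetrahydrofuran fragment. Reprotection, two oxidation-state adjustments and the whole ring A half still follow, and the stereodefined precursor A5 needs its own multistep asymmetric synthesis.
- Comparison: it is stronger on regiocontrol of ring B oxygenation and avoids the fully substituted quinone methide 25. The chosen route buys the ring B oxygens in 20 and uses the same kind of thermal cyclobutenone chemistry on ring A, where it also removes the steric problem at C4; it needs fewer redox steps.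

Alternative 3: The unprimed lactone is cut at C2–C3 and C2–O1 with the carbonyl carbon coming from gas. A chiral bisphosphine palladium catalyst under a carbonylating, reducing atmosphere converts alkenylphenol A7 into cis lactone A6.
- For it: syn addition across the alkene gives the cis C3/C4 relationship directly, both centres come from one catalyst, and ring A comes from a commercial phloroglucinol ether.
- Against it: the alkene is trisubstituted, 1,1-diaryl and attached to a doubly ortho-substituted arene, so hydrometallation should be slow. The catalyst has to tell two electron-rich aryl groups apart. The alkene geometry of A7 must be pure because it becomes relative configuration, and five- versus six-membered carbonylation can compete. The arm of A6 needs deprotection and two oxidations before the second half can be attached.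
- Comparison: it is stronger on direct, catalyst-controlled cis formation. The chosen route sets C4 on a well-behaved conjugate acceptor, carries the arm at the acid oxidation level from the start, and controls ring A regiochemistry by construction.

Key step: step 4

Remark on the chemistry: the ligand in step 2 is defined as the enantiomer that gives (R)-5, and the triazolium salt in step 10 is written in the enantiomeric series expected to give (3'S,4'R)-26; for each, the sense of induction is to be confirmed in a first run, both antipodes being equally accessible.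

## Route

Step 1
Reactants: 1 4-methoxybenzaldehyde; 2 Meldrum's acid (2,2-dimethyl-1,3-dioxane-4,6-dione)
Product: 3 5-(4-methoxybenzylidene)-2,2-dimethyl-1,3-dioxane-4,6-dione
Conditions: H2O, 75 °C
Reagents that add atoms: none
Why: Knoevenagel condensation of an aromatic aldehyde with the strongly C–H acidic dione needs no catalyst in hot water, and the product should crystallise from the medium.

Step 2
Reactants: 3 5-(4-methoxybenzylidene)-2,2-dimethyl-1,3-dioxane-4,6-dione; 4 ethoxyacetylene
Product: 6 benzyl 2-{5-[(1R)-3-ethoxy-1-(4-methoxyphenyl)prop-2-yn-1-yl]-2,2-dimethyl-4,6-dioxo-1,3-dioxan-5-yl}acetate, via conjugate adduct 5 (not isolated)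
Conditions: Cu(OAc)2·H2O (10 mol%), sodium L-ascorbate (NaC6H7O6, 20 mol%), N-PINAP (10 mol%; centre and axis of like configuration, in whichever enantiomeric series gives (R)-5), H2O/t-BuOH, 0 °C; then NaHCO3, BrCH2CO2Bn, Bu4NBr (10 mol%), CH2Cl2/H2O, 0 °C → rt
Reagents that add atoms: benzyl bromoacetate, BrCC(=O)OCc1ccccc1
Why: Copper-catalysed asymmetric conjugate alkynylation of an arylidene Meldrum's acid with a terminal alkyne: ascorbate reduces divalent copper to the monovalent state, and the acetylide of 4, held by the chiral P,N ligand, adds to one enantiotopic face of 3 and sets C4 as (R). Adduct 5 is not isolated because its acidic C–H could protonate the ynol ether; it is converted to its enolate and C-alkylated under phase transfer, which installs C3' and C2'.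

Step 3
Reactants: 6 benzyl 2-{5-[(1R)-3-ethoxy-1-(4-methoxyphenyl)prop-2-yn-1-yl]-2,2-dimethyl-4,6-dioxo-1,3-dioxan-5-yl}acetate
Product: 8 tribenzyl (3R)-5-ethoxy-3-(4-methoxyphenyl)pent-4-yne-1,2,2-tricarboxylate, via sodium carboxylate 7 (not isolated)
Conditions: BnOH (1.2 equiv), NaH, THF, 0 → 40 °C; then BnBr, Bu4NI (cat.), DMF, rt
Reagents that add atoms: benzyl alcohol, OCc1ccccc1; benzyl bromide, BrCc1ccccc1
Why: Alkoxide opening of the 5,5-disubstituted Meldrum's acid (acyl substitution with loss of acetone) and O-alkylation of carboxylate 7 give the open-chain malonate without exposing the acid-labile ynol ether to a free carboxylic acid. Both epimers of 7 converge on 8.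

Step 4
Reactants: 8 tribenzyl (3R)-5-ethoxy-3-(4-methoxyphenyl)pent-4-yne-1,2,2-tricarboxylate; 9 3-ethoxycyclobut-2-en-1-one
Product: 14 tribenzyl (3R)-3-(2,4-diethoxy-6-hydroxyphenyl)-3-(4-methoxyphenyl)propane-1,2,2-tricarboxylate, via vinylketene 10 (not isolated), via vinylcyclobutenone 11 (not isolated), via dienylketene 12 (not isolated), via cyclohexadienone 13 (not isolated)
Conditions: 9 (1.5 equiv, two portions), toluene, 80 °C, then 110 °C, argon
Reagents that add atoms: none
Why: Danheiser benzannulation: at 80 °C cyclobutenone 9 undergoes 4π-electrocyclic opening to vinylketene 10, whose carbonyl carbon bonds to the nucleophilic alkyne carbon of 8 (the one carrying C4, remote from oxygen) while its α-carbon bonds to the oxygen-bearing alkyne carbon, a four-membered closure by [2+2] cycloaddition that forms C8a–C4a and C5–C6 in 11. Cyclobutenone 11 opens (4π) to dienylketene 12, which closes the six-membered ring by 6π-electrocyclisation (C8–C8a) to 13, and enolisation gives phenol 14. The closest known reaction type is the benzannulation of cyclobutenones with alkoxyalkynes to resorcinol monoethers; the 3-ethoxy group of 9 adds the third oxygen. No stereocentre is created. The step needs regioselectivity, and the polarisation of the ynol ether secures it: the side chain ends up between the new hydroxyl and the ethoxy group, which is the C8a/C4a/C5 sequence with the phenol placed for lactonisation. It also needs the propargylic C4 centre of 8 to survive, which the neutral, base-free medium allows, and it needs the ethyl ynol ether to outlast retro-ene loss of ethylene, which is why the temperature is raised to 110 °C only after 8 is consumed. The excess of 9 is kept small so that acylation of the hindered phenol by 10 stays minor.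

Step 5
Reactants: 14 tribenzyl (3R)-3-(2,4-diethoxy-6-hydroxyphenyl)-3-(4-methoxyphenyl)propane-1,2,2-tricarboxylate
Product: 15 benzyl (4R)-3-[2-(benzyloxy)-2-oxoethyl]-5,7-diethoxy-4-(4-methoxyphenyl)-2-oxo-3,4-dihydro-2H-chromene-3-carboxylate (both C3 epimers)
Conditions: p-TsOH·H2O (10 mol%), toluene, 90 °C
Reagents that add atoms: none
Why: Acid-catalysed intramolecular transesterification; the six-membered lactone onto either malonate ester is favoured over the seven-membered one and is driven by the crowded, gem-disubstituted environment around C4a and C3. Both C3 epimers are carried on because C3 becomes planar in step 6, and any 15 already formed in step 4 is combined here.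

Step 6
Reactants: 15 benzyl (4R)-3-[2-(benzyloxy)-2-oxoethyl]-5,7-diethoxy-4-(4-methoxyphenyl)-2-oxo-3,4-dihydro-2H-chromene-3-carboxylate
Product: 18 2-[(3R,4R)-5,7-diethoxy-4-(4-methoxyphenyl)-2-oxo-3,4-dihydro-2H-chromen-3-yl]acetic acid, via diacid 16 (not isolated), via lactone enol 17 (not isolated)
Conditions: H2 (1 atm), Pd/C (10 wt%), EtOAc, rt; filter; toluene, 90 °C
Reagents that add atoms: none
Why: Hydrogenolysis of both benzyl esters gives 16, whose carboxyl β to the lactone carbonyl is lost on gentle heating through the cyclic transition state to give enol 17. The C4 anisyl group, held pseudoaxial by the peri C5 ethoxy group, shields one face, so C3 should be protonated anti to it, which places the acetic acid arm cis to the aryl group (3R,4R). No base is present to equilibrate towards the trans isomer.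

Step 7
Reactants: 18 2-[(3R,4R)-5,7-diethoxy-4-(4-methoxyphenyl)-2-oxo-3,4-dihydro-2H-chromen-3-yl]acetic acid
Product: 19 4-nitrophenyl 2-[(3R,4R)-5,7-diethoxy-4-(4-methoxyphenyl)-2-oxo-3,4-dihydro-2H-chromen-3-yl]acetate
Conditions: 4-nitrophenol, EDC·HCl, CH2Cl2, 0 °C → rt
Reagents that add atoms: 4-nitrophenol, Oc1ccc(cc1)[N+](=O)[O-]
Why: Carbodiimide esterification of an unhindered primary carboxylic acid; DMAP is left out so that the epimerisable C3–H next to the lactone carbonyl does not meet a base.

Step 8
Reactants: 20 1,2,3,4-tetramethoxybenzene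
Product: 23 2,3,4,5-tetramethoxyphenol, via aryllithium 21 (not isolated), via arylboronate 22 (not isolated)
Conditions: n-BuLi, TMEDA, THF, 0 °C; B(OMe)3, −78 °C → rt; 30% H2O2, AcOH, 0 °C
Reagents that add atoms: hydrogen peroxide, OO; trimethyl borate, COB(OC)OC (its atoms stay only in intermediate 22)
Why: Directed ortho-lithiation next to a methoxy group (the two free positions are equivalent), borylation and oxidative conversion of the C–B bond to C–O.

Step 9
Reactants: 23 2,3,4,5-tetramethoxyphenol; 1 4-methoxybenzaldehyde
Product: 24 3,4,5,6-tetramethoxy-2-[(4-methoxyphenyl)(4-methylbenzenesulfonyl)methyl]phenol (racemic)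
Conditions: p-TolSO2Na, HCO2H/H2O, rt
Reagents that add atoms: sodium p-toluenesulfinate, Cc1ccc(cc1)S(=O)[O-].[Na+]
Why: Acid-mediated three-component condensation: Friedel–Crafts hydroxyalkylation at the only free ring position, ortho to the hydroxyl, then capture of the stabilised benzylic cation by sulfinate. The sulfone is a storable precursor of the ortho-quinone methide, and its stereocentre is erased on elimination.

Step 10
Reactants: 19 4-nitrophenyl 2-[(3R,4R)-5,7-diethoxy-4-(4-methoxyphenyl)-2-oxo-3,4-dihydro-2H-chromen-3-yl]acetate; 24 3,4,5,6-tetramethoxy-2-[(4-methoxyphenyl)(4-methylbenzenesulfonyl)methyl]phenol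
Product: 26 (3S,3'S,4R,4'R)-5,7-diethoxy-5',6',7',8'-tetramethoxy-4,4'-bis(4-methoxyphenyl)-[3,3'-bichromane]-2,2'-dione, via ortho-quinone methide 25 (not isolated)
Conditions: (5aS,10bR)-2-mesityl-5a,10b-dihydro-4H,6H-indeno[2,1-b][1,2,4]triazolo[4,3-d][1,4]oxazin-2-ium chloride (20 mol%), K2CO3 (3 equiv), 4 Å MS, THF, 0 °C → rt
Reagents that add atoms: none
Why: Carbene-catalysed formal [4+2] annulation: the carbene displaces 4-nitrophenoxide from 19 and deprotonation gives the azolium enolate, while carbonate eliminates sulfinate from 24 to give 25; the enolate carbon (C3') adds to the methide carbon (C4') and the phenoxide then acylates at C2' with release of the carbene. The endo-type approach of the Z-enolate should give the 3',4'-cis lactone and the aminoindanol backbone selects the enolate face, so C3' and C4' are set (S,R) under catalyst control. The mild heterogeneous base is chosen to leave C3–H untouched.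

Step 11
Reactants: 26 (3S,3'S,4R,4'R)-5,7-diethoxy-5',6',7',8'-tetramethoxy-4,4'-bis(4-methoxyphenyl)-[3,3'-bichromane]-2,2'-dione
Product: 27 (3S,3'S,4R,4'R)-5,5',6',7,7',8'-hexahydroxy-4,4'-bis(4-hydroxyphenyl)-[3,3'-bichromane]-2,2'-dione (CNP0064734.1)
Conditions: BBr3 (20 equiv), CH2Cl2, −78 °C → rt, argon; MeOH; degassed aqueous ascorbic acid work-up
Reagents that add atoms: none
Why: Lewis-acid cleavage of all eight aryl alkyl ethers by bromide attack on the O-alkyl carbon of the boron-complexed ether. The aryl lactones have no alkyl C–O bond to cleave and should survive, and the degassed reductive work-up protects the tetrahydroxy ring from air oxidation.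

## Compound list

1 | 4-methoxybenzaldehyde | COc1ccc(C=O)cc1 | starting material
2 | Meldrum's acid (2,2-dimethyl-1,3-dioxane-4,6-dione) | CC1(C)OC(=O)CC(=O)O1 | starting material
3 | 5-(4-methoxybenzylidene)-2,2-dimethyl-1,3-dioxane-4,6-dione | COc1ccc(C=C2C(=O)OC(C)(C)OC2=O)cc1 | intermediate
4 | ethoxyacetylene | CCOC#C | starting material
5 | 5-[(1R)-3-ethoxy-1-(4-methoxyphenyl)prop-2-yn-1-yl]-2,2-dimethyl-1,3-dioxane-4,6-dione | CCOC#C[C@@H](c1ccc(OC)cc1)C1C(=O)OC(C)(C)OC1=O | intermediate
6 | benzyl 2-{5-[(1R)-3-ethoxy-1-(4-methoxyphenyl)prop-2-yn-1-yl]-2,2-dimethyl-4,6-dioxo-1,3-dioxan-5-yl}acetate | CCOC#C[C@@H](c1ccc(OC)cc1)C1(CC(=O)OCc2ccccc2)C(=O)OC(C)(C)OC1=O | intermediate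
7 | sodium (3R)-2-[(benzyloxy)carbonyl]-2-[2-(benzyloxy)-2-oxoethyl]-5-ethoxy-3-(4-methoxyphenyl)pent-4-ynoate (both C2 epimers) | CCOC#C[C@@H](c1ccc(OC)cc1)C(CC(=O)OCc1ccccc1)(C(=O)OCc1ccccc1)C(=O)[O-].[Na+] | intermediate
8 | tribenzyl (3R)-5-ethoxy-3-(4-methoxyphenyl)pent-4-yne-1,2,2-tricarboxylate | CCOC#C[C@@H](c1ccc(OC)cc1)C(CC(=O)OCc1ccccc1)(C(=O)OCc1ccccc1)C(=O)OCc1ccccc1 | intermediate
9 | 3-ethoxycyclobut-2-en-1-one | CCOC1=CC(=O)C1 | starting material
10 | 3-ethoxybuta-1,3-dien-1-one ((1-ethoxyvinyl)ketene) | CCOC(=C)C=C=O | intermediate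
11 | tribenzyl (3R)-3-[2-ethoxy-3-(1-ethoxyethenyl)-4-oxocyclobut-1-en-1-yl]-3-(4-methoxyphenyl)propane-1,2,2-tricarboxylate (both epimers at the ring CH) | CCOC1=C([C@@H](c2ccc(OC)cc2)C(CC(=O)OCc2ccccc2)(C(=O)OCc2ccccc2)C(=O)OCc2ccccc2)C(=O)C1C(=C)OCC | intermediate
12 | tribenzyl (3R,5E)-5,7-diethoxy-3-(4-methoxyphenyl)-4-(oxomethylidene)octa-5,7-diene-1,2,2-tricarboxylate | CCOC(=C)\C=C(OCC)/C(=C=O)[C@@H](c1ccc(OC)cc1)C(CC(=O)OCc1ccccc1)(C(=O)OCc1ccccc1)C(=O)OCc1ccccc1 | intermediate
13 | tribenzyl (3R)-3-(2,4-diethoxy-6-oxocyclohexa-1,3-dien-1-yl)-3-(4-methoxyphenyl)propane-1,2,2-tricarboxylate | CCOC1=CC(OCC)=C([C@@H](c2ccc(OC)cc2)C(CC(=O)OCc2ccccc2)(C(=O)OCc2ccccc2)C(=O)OCc2ccccc2)C(=O)C1 | intermediate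
14 | tribenzyl (3R)-3-(2,4-diethoxy-6-hydroxyphenyl)-3-(4-methoxyphenyl)propane-1,2,2-tricarboxylate | CCOc1cc(OCC)cc(O)c1[C@@H](c1ccc(OC)cc1)C(CC(=O)OCc1ccccc1)(C(=O)OCc1ccccc1)C(=O)OCc1ccccc1 | intermediate
15 | benzyl (4R)-3-[2-(benzyloxy)-2-oxoethyl]-5,7-diethoxy-4-(4-methoxyphenyl)-2-oxo-3,4-dihydro-2H-chromene-3-carboxylate (both C3 epimers) | O=C1Oc2cc(OCC)cc(OCC)c2[C@@H](c2ccc(OC)cc2)C1(CC(=O)OCc1ccccc1)C(=O)OCc1ccccc1 | intermediate
16 | (4R)-3-(carboxymethyl)-5,7-diethoxy-4-(4-methoxyphenyl)-2-oxo-3,4-dihydro-2H-chromene-3-carboxylic acid (both C3 epimers) | O=C1Oc2cc(OCC)cc(OCC)c2[C@@H](c2ccc(OC)cc2)C1(CC(=O)O)C(=O)O | intermediate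
17 | 2-[(4R)-5,7-diethoxy-2-hydroxy-4-(4-methoxyphenyl)-4H-chromen-3-yl]acetic acid | OC(=O)CC1=C(O)Oc2cc(OCC)cc(OCC)c2[C@H]1c1ccc(OC)cc1 | intermediate
18 | 2-[(3R,4R)-5,7-diethoxy-4-(4-methoxyphenyl)-2-oxo-3,4-dihydro-2H-chromen-3-yl]acetic acid (3,4-cis) | O=C1Oc2cc(OCC)cc(OCC)c2[C@@H](c2ccc(OC)cc2)[C@H]1CC(=O)O | intermediate
19 | 4-nitrophenyl 2-[(3R,4R)-5,7-diethoxy-4-(4-methoxyphenyl)-2-oxo-3,4-dihydro-2H-chromen-3-yl]acetate | O=C1Oc2cc(OCC)cc(OCC)c2[C@@H](c2ccc(OC)cc2)[C@H]1CC(=O)Oc1ccc(cc1)[N+](=O)[O-] | intermediate
20 | 1,2,3,4-tetramethoxybenzene | COc1ccc(OC)c(OC)c1OC | starting material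
21 | (2,3,4,5-tetramethoxyphenyl)lithium | [Li]c1cc(OC)c(OC)c(OC)c1OC | intermediate
22 | dimethyl (2,3,4,5-tetramethoxyphenyl)boronate | COB(OC)c1cc(OC)c(OC)c(OC)c1OC | intermediate
23 | 2,3,4,5-tetramethoxyphenol | Oc1cc(OC)c(OC)c(OC)c1OC | intermediate
24 | 3,4,5,6-tetramethoxy-2-[(4-methoxyphenyl)(4-methylbenzenesulfonyl)methyl]phenol (racemic) | Oc1c(C(c2ccc(OC)cc2)S(=O)(=O)c2ccc(C)cc2)c(OC)c(OC)c(OC)c1OC | intermediate
25 | 2,3,4,5-tetramethoxy-6-(4-methoxybenzylidene)cyclohexa-2,4-dien-1-one | O=C1C(OC)=C(OC)C(OC)=C(OC)C1=Cc1ccc(OC)cc1 | intermediate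
26 | (3S,3'S,4R,4'R)-5,7-diethoxy-5',6',7',8'-tetramethoxy-4,4'-bis(4-methoxyphenyl)-[3,3'-bichromane]-2,2'-dione | O=C1Oc2cc(OCC)cc(OCC)c2[C@@H](c2ccc(OC)cc2)[C@H]1[C@H]1C(=O)Oc2c(OC)c(OC)c(OC)c(OC)c2[C@H]1c1ccc(OC)cc1 | intermediate
27 | (3S,3'S,4R,4'R)-5,5',6',7,7',8'-hexahydroxy-4,4'-bis(4-hydroxyphenyl)-[3,3'-bichromane]-2,2'-dione (CNP0064734.1) | O=C1Oc2cc(O)cc(O)c2[C@@H](c2ccc(O)cc2)[C@H]1[C@H]1C(=O)Oc2c(O)c(O)c(O)c(O)c2[C@H]1c1ccc(O)cc1 | target

## Step count and least certain steps

Total: 11 steps. Longest linear sequence: 9 steps (steps 1 to 7, 10 and 11). Sulfone 24 takes two further steps (8 and 9).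

Step 4 (key step). The bimolecular [2+2] between vinylketene 10 and the hindered internal ynol ether may be slow, so dimerisation of the ketene can take over. If opening of 9 needs more heat, retro-ene fragmentation of the ethyl ynol ether competes. Acylation of the product phenol by excess ketene is a further loss. The fallback gives up arene construction and attaches a preformed ring A. It sets out from 1 and 3,5-diethoxyphenol F1, which are condensed with sodium p-toluenesulfinate in aqueous formic acid to sulfone F2. Dibenzyl malonate F3 is alkylated with benzyl bromoacetate (NaH, THF) to tribenzyl ethane-1,1,2-tricarboxylate F4. With a cinchona-derived bifunctional squaramide and aqueous carbonate, F2 loses sulfinate to the ortho-quinone methide F5, which takes up the malonate F4 on one face to give 14, where the route is rejoined before step 5. Its own weak points are competing substitution between the two ethoxy groups when F2 is made and the low reactivity of a tertiary malonate.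

Step 2. An alkoxyacetylene is a new partner for this conjugate alkynylation. The ynol ether may be protonated or hydrated in the aqueous medium or by the C–H acidic adduct, the enol may cyclise onto the alkyne under copper, 3 may undergo retro-condensation in water, and facial selectivity may be low. The fallback sets out from 3 and 4 and uses stoichiometric acetylide chemistry with a resolution. Compound 4 is deprotonated with n-BuLi (THF, −78 °C) to lithium ethoxyacetylide F6, which adds 1,4 to 3 to give the racemic lithium enolate F7. This is alkylated in the same flask with benzyl bromoacetate (DMPU) to racemic F8. Preparative chiral-phase SFC separates 6 from its (S)-enantiomer F9, and the route is rejoined at 6.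

Step 6. Facial discrimination in the protonation of enol 17 may be insufficient, thermal equilibration towards the trans isomer may set in, and anhydride formation between the two acids of 16 may compete with decarboxylation. The fallback sets out from the mixture of 18 and its C3 epimer, the trans acid 2-[(3S,4R)-5,7-diethoxy-4-(4-methoxyphenyl)-2-oxo-3,4-dihydro-2H-chromen-3-yl]acetic acid F10. LiHMDS (2.2 equiv, THF, −78 °C) gives the dilithium carboxylate–lactone enolate F11; the carboxylate forms first and directs the second deprotonation to the more acidic lactone C3–H. A quench at −78 °C with 2,6-di-tert-butyl-4-methylphenol protonates C3 anti to the C4 aryl group and returns to 18.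

Step 10. The new bond joins two hindered carbons, so the annulation may be slow. The C5' methoxy group can force the methide aryl group of 25 into the other alkene geometry, which would erode the cis selectivity at C3'/C4'. Base may epimerise C3, and catalyst and substrate control may be mismatched. The fallback sets out from 19 and 24, accepts the mixture of C3/C3' epimers F12 (C4' still set by the catalyst) and corrects both α-centres together. LiHMDS (2.5 equiv, THF, −78 °C) gives the dilithium bis-enolate F13. Low-temperature protonation with a hindered phenol should deliver hydrogen to each enolate anti to its own C4 aryl group, which is the cis,cis arrangement of 26, where the route is rejoined.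

Step 11. Cleavage of the hindered ethyl ethers may be incomplete, the diarylmethine carbons may ionise in the acidic medium, and the tetrahydroxy ring may be oxidised during isolation. The fallback sets out from 26 and isolates a stable derivative. After the BBr3 treatment the crude polyphenol is acetylated in the same flask (Ac2O, pyridine) to the octaacetate F14, which is purified by chromatography. Mild methanolysis of the aryl acetates (NH4OAc, degassed aqueous MeOH, argon) then releases 27; the hindered lactones should react more slowly than the acetates.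

## Further compounds

F1 | step 4 | 3,5-diethoxyphenol | CCOc1cc(O)cc(OCC)c1
F2 | step 4 | 3,5-diethoxy-2-[(4-methoxyphenyl)(4-methylbenzenesulfonyl)methyl]phenol (racemic) | CCOc1cc(O)c(C(c2ccc(OC)cc2)S(=O)(=O)c2ccc(C)cc2)c(OCC)c1
F3 | step 4 | dibenzyl malonate | O=C(CC(=O)OCc1ccccc1)OCc1ccccc1
F4 | step 4 | tribenzyl ethane-1,1,2-tricarboxylate | O=C(CC(C(=O)OCc1ccccc1)C(=O)OCc1ccccc1)OCc1ccccc1
F5 | step 4 | 3,5-diethoxy-6-(4-methoxybenzylidene)cyclohexa-2,4-dien-1-one | O=C1C=C(OCC)C=C(OCC)C1=Cc1ccc(OC)cc1
F6 | step 2 | lithium ethoxyacetylide | [Li]C#COCC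
F7 | step 2 | lithium enolate of racemic 5-[3-ethoxy-1-(4-methoxyphenyl)prop-2-yn-1-yl]-2,2-dimethyl-1,3-dioxane-4,6-dione | CCOC#CC(c1ccc(OC)cc1)C1=C([O-])OC(C)(C)OC1=O.[Li+]
F8 | step 2 | racemic benzyl 2-{5-[3-ethoxy-1-(4-methoxyphenyl)prop-2-yn-1-yl]-2,2-dimethyl-4,6-dioxo-1,3-dioxan-5-yl}acetate | CCOC#CC(c1ccc(OC)cc1)C1(CC(=O)OCc2ccccc2)C(=O)OC(C)(C)OC1=O
F9 | step 2 | benzyl 2-{5-[(1S)-3-ethoxy-1-(4-methoxyphenyl)prop-2-yn-1-yl]-2,2-dimethyl-4,6-dioxo-1,3-dioxan-5-yl}acetate | CCOC#C[C@H](c1ccc(OC)cc1)C1(CC(=O)OCc2ccccc2)C(=O)OC(C)(C)OC1=O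
F10 | step 6 | 2-[(3S,4R)-5,7-diethoxy-4-(4-methoxyphenyl)-2-oxo-3,4-dihydro-2H-chromen-3-yl]acetic acid (3,4-trans) | O=C1Oc2cc(OCC)cc(OCC)c2[C@@H](c2ccc(OC)cc2)[C@@H]1CC(=O)O
F11 | step 6 | dilithium 2-[(4R)-5,7-diethoxy-4-(4-methoxyphenyl)-2-oxido-4H-chromen-3-yl]acetate | [Li+].[Li+].[O-]C(=O)CC1=C([O-])Oc2cc(OCC)cc(OCC)c2[C@H]1c1ccc(OC)cc1
F12 | step 10 | (4R,4'R)-5,7-diethoxy-5',6',7',8'-tetramethoxy-4,4'-bis(4-methoxyphenyl)-[3,3'-bichromane]-2,2'-dione (mixture of C3/C3' epimers) | O=C1Oc2cc(OCC)cc(OCC)c2[C@@H](c2ccc(OC)cc2)C1C1C(=O)Oc2c(OC)c(OC)c(OC)c(OC)c2[C@H]1c1ccc(OC)cc1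
F13 | step 10 | dilithium (4R,4'R)-5,7-diethoxy-5',6',7',8'-tetramethoxy-4,4'-bis(4-methoxyphenyl)-4H,4'H-[3,3'-bichromene]-2,2'-diolate | [Li+].[Li+].[O-]C1=C(C2=C([O-])Oc3c(OC)c(OC)c(OC)c(OC)c3[C@H]2c2ccc(OC)cc2)[C@H](c2ccc(OC)cc2)c2c(OCC)cc(OCC)cc2O1
F14 | step 11 | (3S,3'S,4R,4'R)-5,5',6',7,7',8'-hexaacetoxy-4,4'-bis(4-acetoxyphenyl)-[3,3'-bichromane]-2,2'-dione | O=C1Oc2cc(OC(C)=O)cc(OC(C)=O)c2[C@@H](c2ccc(OC(C)=O)cc2)[C@H]1[C@H]1C(=O)Oc2c(OC(C)=O)c(OC(C)=O)c(OC(C)=O)c(OC(C)=O)c2[C@H]1c1ccc(OC(C)=O)cc1
A1 | alternative 1 | (3S,3'S,4R,4'R)-5,5',6',7,7',8'-hexamethoxy-4,4'-bis(4-methoxyphenyl)-[3,3'-bichromane]-2,2'-dione | O=C1Oc2cc(OC)cc(OC)c2[C@@H](c2ccc(OC)cc2)[C@H]1[C@H]1C(=O)Oc2c(OC)c(OC)c(OC)c(OC)c2[C@H]1c1ccc(OC)cc1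
A2 | alternative 1 | 4-nitrophenyl 2-[(3R,4R)-5,6,7,8-tetramethoxy-4-(4-methoxyphenyl)-2-oxo-3,4-dihydro-2H-chromen-3-yl]acetate | O=C(C[C@H]1C(=O)Oc2c(OC)c(OC)c(OC)c(OC)c2[C@H]1c1ccc(OC)cc1)Oc1ccc(cc1)[N+](=O)[O-]
A3 | alternative 1 | 3,5-dimethoxy-2-[(4-methoxyphenyl)(4-methylbenzenesulfonyl)methyl]phenol | COc1cc(O)c(C(c2ccc(OC)cc2)S(=O)(=O)c2ccc(C)cc2)c(OC)c1
A4 | alternative 2 | 6,7-dimethoxy-4-(4-methoxyphenyl)-2,3,3a,9a-tetrahydro-4H-furo[2,3-b]chromene-5,8-diol | C1CO[C@H]2Oc3c(O)c(OC)c(OC)c(O)c3[C@H]([C@@H]12)c1ccc(OC)cc1
A5 | alternative 2 | 4-hydroxy-2,3-dimethoxy-4-[4-(4-methoxyphenyl)-2,3,3a,7a-tetrahydro-4H-furo[2,3-b]pyran-6-yl]cyclobut-2-en-1-one | C1CO[C@H]2OC(=C[C@H]([C@@H]12)c1ccc(OC)cc1)C1(O)C(=O)C(OC)=C1OC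
A6 | alternative 3 | (3R,4R)-3-{2-[(tert-butyldimethylsilyl)oxy]ethyl}-5,7-dimethoxy-4-(4-methoxyphenyl)-3,4-dihydro-2H-chromen-2-one | O=C1Oc2cc(OC)cc(OC)c2[C@@H](c2ccc(OC)cc2)[C@H]1CCO[Si](C)(C)C(C)(C)C
A7 | alternative 3 | 2-[(1Z)-4-[(tert-butyldimethylsilyl)oxy]-1-(4-methoxyphenyl)but-1-en-1-yl]-3,5-dimethoxyphenol | COc1ccc(cc1)/C(=C/CCO[Si](C)(C)C(C)(C)C)c1c(O)cc(OC)cc1OC
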